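The route rests on cutting ring C of the flavanone half at O1–C8a and C4–C4a. Ring A leaves as 3,5-bis(benzyloxy)benzyne, and O1, C2, C3 and C4 remain as an (S)-4-aryl-β-lactone. In the key step the aryne inserts into the acyl–oxygen bond. The four-membered lactone grows by C8a and C4a into the six-membered pyranone, and ring A is joined through two bonds. C2 keeps its configuration because C2–O1 is never broken. The step exploits the ortho O1/C4 pair on ring A and the C5 oxygen beside C4a, which polarises the aryne. The precursor is a strained lactone on a biaryl that already carries the protected apigenin half.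

Key step: step 11

Assumption: 3,5-bis(benzyloxy)phenol is taken as a catalogue compound; flavonoid numbering is used for the flavanone half (rings A, B and C; O1, C2, C3, C4, C4a, C5 to C8, C8a).

Step 1
Reactants: 1 2',4',6'-trihydroxyacetophenone
Product: 2 1-[2,4-bis(benzyloxy)-6-hydroxyphenyl]ethanone
Conditions: BnBr (2 equiv), K2CO3, DMF, 25 °C
Reagents that add atoms: benzyl bromide BrCc1ccccc1
Why: Williamson etherification in which the hydroxyl hydrogen-bonded to the acetyl carbonyl is the least nucleophilic and should stay free when only two equivalents of benzyl bromide are offered.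

Step 2
Reactants: 3 3-bromo-4-hydroxybenzaldehyde
Product: 4 4-(benzyloxy)-3-bromobenzaldehyde
Conditions: BnBr, K2CO3, DMF, 25 °C
Reagents that add atoms: benzyl bromide BrCc1ccccc1
Why: Williamson etherification of an acidic para-formylphenol, with the aldehyde and the aryl bromide inert to carbonate base.

Step 3
Reactants: 2 1-[2,4-bis(benzyloxy)-6-hydroxyphenyl]ethanone; 4 4-(benzyloxy)-3-bromobenzaldehyde
Product: 5 (E)-1-[2,4-bis(benzyloxy)-6-hydroxyphenyl]-3-[4-(benzyloxy)-3-bromophenyl]prop-2-en-1-one
Conditions: KOH, EtOH/THF, 25 °C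
Reagents that add atoms: none
Why: Claisen–Schmidt condensation in which the methyl ketone enolate adds to the non-enolisable aldehyde and dehydration should give the conjugated E-enone.

Step 4
Reactants: 5 (E)-2'-hydroxychalcone
Product: 6 5,7-bis(benzyloxy)-2-[4-(benzyloxy)-3-bromophenyl]-4H-chromen-4-one
Conditions: I2 (10 mol %), DMSO, 120 °C
Reagents that add atoms: none
Why: Iodine-catalysed dehydrogenative cyclisation of a 2'-hydroxychalcone with DMSO as terminal oxidant, a standard flavone synthesis that tolerates benzyl ethers and the aryl bromide.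

Step 5
Reactants: 6 3'-bromoflavone tribenzyl ether
Product: 7 5,7-bis(benzyloxy)-2-[4-(benzyloxy)-3-(4,4,5,5-tetramethyl-1,3,2-dioxaborolan-2-yl)phenyl]-4H-chromen-4-one
Conditions: B2pin2, Pd(dppf)Cl2 (5 mol %), KOAc, 1,4-dioxane, 90 °C
Reagents that add atoms: bis(pinacolato)diboron CC1(C)OB(B2OC(C)(C)C(C)(C)O2)OC1(C)C
Why: Miyaura borylation of an aryl bromide, in which the weak base KOAc prevents homocoupling and leaves the chromenone untouched.

Step 6
Reactants: 7 flavone 3'-boronic ester; 3 3-bromo-4-hydroxybenzaldehyde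
Product: 8 3-{2-(benzyloxy)-5-[5,7-bis(benzyloxy)-4-oxo-4H-chromen-2-yl]phenyl}-4-hydroxybenzaldehyde
Conditions: Pd(OAc)2 (5 mol %), SPhos, K3PO4, 1,4-dioxane/H2O, 80 °C
Reagents that add atoms: none
Why: Suzuki–Miyaura coupling in which the bulky electron-rich phosphine should handle the ortho,ortho'-dioxygenated biaryl and the free phenol is carried as its phenoxide, leaving exactly one hydroxyl open for differentiation.

Step 7
Reactants: 8 biaryl hydroxyaldehyde
Product: 9 benzyl 2-{2-(benzyloxy)-5-[5,7-bis(benzyloxy)-4-oxo-4H-chromen-2-yl]phenyl}-4-formylphenyl carbonate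
Conditions: CbzCl, Et3N, DMAP (cat.), CH2Cl2, 0 °C
Reagents that add atoms: benzyl chloroformate O=C(Cl)OCc1ccccc1
Why: O-acylation with a chloroformate turns the para oxygen from a strong donor into a weakly donating carbonate, which activates the aldehyde, protects the later benzylic C–O bond against ionisation and falls off under the final hydrogenolysis.

Step 8
Reactants: 9 biaryl aldehyde carbonate
Product: 10 benzyl 2-{2-(benzyloxy)-5-[5,7-bis(benzyloxy)-4-oxo-4H-chromen-2-yl]phenyl}-4-[(2S)-4-oxooxetan-2-yl]phenyl carbonate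
Conditions: AcCl (slow addition), i-Pr2NEt, O-trimethylsilylquinidine (15 mol %), LiClO4, CH2Cl2/Et2O, −78 to −40 °C
Reagents that add atoms: acetyl chloride CC(=O)Cl
Why: Cinchona-alkaloid/lithium co-catalysed ketene–aldehyde [2+2] cycloaddition (acyl halide–aldehyde cyclocondensation), in which the chiral ammonium enolate of ketene adds to one face of the lithium-bound aldehyde and lactonises, so the catalyst sets C2 as S (sense assigned by analogy and to be verified on 10, the pseudo-enantiomeric O-trimethylsilylquinine giving the antipode).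

Step 9
Reactants: 11 3,5-bis(benzyloxy)phenol
Product: 12 3,5-bis(benzyloxy)-2-bromophenol
Conditions: NBS (1 equiv), i-Pr2NH (10 mol %), CH2Cl2, −78 to 0 °C
Reagents that add atoms: N-bromosuccinimide O=C1CCC(=O)N1Br
Why: Amine-catalysed ortho-selective electrophilic bromination of a phenol, helped by the equivalence of the two ortho positions and by the greater crowding of the carbon between the two benzyloxy groups.

Step 10
Reactants: 12 3,5-bis(benzyloxy)-2-bromophenol
Product: 15 3,5-bis(benzyloxy)-2-(trimethylsilyl)phenyl trifluoromethanesulfonate, via aryl silyl ether 13 (not isolated), via lithium silylphenoxide 14 (not isolated)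
Conditions: HMDS, THF, 65 °C, then evaporation; n-BuLi, THF, −78 °C; Tf2O, −78 to 0 °C
Reagents that add atoms: hexamethyldisilazane C[Si](C)(C)N[Si](C)(C)C; trifluoromethanesulfonic anhydride O=S(=O)(OS(=O)(=O)C(F)(F)F)C(F)(F)F
Why: O-silylation, bromine–lithium exchange, retro-Brook O-to-C silyl shift and triflation of the resulting phenoxide form the standard sequence to ortho-silylaryl triflates, the exchange being much faster at −78 °C than benzylic deprotonation.

Step 11
Reactants: 10 (S)-β-lactone carbonate; 15 ortho-silylaryl triflate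
Product: 18 benzyl 2-{2-(benzyloxy)-5-[5,7-bis(benzyloxy)-4-oxo-4H-chromen-2-yl]phenyl}-4-[(2S)-5,7-bis(benzyloxy)-4-oxochroman-2-yl]phenyl carbonate, via 3,5-bis(benzyloxy)benzyne 16 (not isolated), via O-aryloxetanonium zwitterion 17 (not isolated)
Conditions: CsF, MeCN/toluene, 25 °C, slow addition of 15 (excess)
Reagents that add atoms: none
Why: Proposed new method: Fluoride-induced 1,2-elimination from 15 releases aryne 16, the ring oxygen of the strained lactone 10 adds to it to give zwitterion 17, and the aryl anion of 17 attacks the neighbouring, unusually electrophilic lactone carbonyl with scission of the acyl–oxygen bond, so that C8a and C4a are inserted between O1 and C4 and the strain of both partners is released. The closest known reaction types are the aryne sigma-insertion into the N–C(O) bond of β-lactams and cyclic ureas (a two-atom ring expansion), the aryne insertion into the C–O bond of carboxylic acids and the aryne–salicylate annulation to xanthones. The pyranone is the only ring formed: the C4a–C4 bond closes in a 4-exo-trig attack inside 17, and the acyl–oxygen scission that follows merges the two fused four-membered rings into the six-membered ring C. No new stereocentre arises, since C2 is a spectator whose bond to O1 is never broken (this also holds if fluoride first opens the acyl–oxygen bond reversibly and the alkoxide captures the aryne), so the S configuration of 10 should be carried unchanged into 18. The regioselectivity needed (O1 to C8a, C4 to C4a) is secured by the benzyloxy group next to the triple bond, which by induction and ring distortion steers nucleophiles to the distal aryne carbon and leaves the anion beside itself. The chemoselectivity needed (acyl–oxygen rather than benzylic alkyl–oxygen cleavage, no ionisation at C2) is supported by the carbonate on ring B, which makes the aryl group a poor cation stabiliser, and by the short distance between anion and carbonyl in 17.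

Step 12
Reactants: 18 fully protected flavanone–flavone
Product: 19 (2S)-2,3-dihydro-3',3'''-biapigenin (target)
Conditions: H2 (1 atm), Pd/C, THF/MeOH, 25 °C
Reagents that add atoms: none
Why: Catalytic hydrogenolysis cleaves the five aryl benzyl ethers and the benzyl carbonate (which then loses CO2) under neutral conditions, so C2 is not exposed to base-induced retro-oxa-Michael opening, and debenzylation is expected to be much faster than reduction of the flavone double bond or of the C2–O1 bond.

Compound list
1 | 2',4',6'-trihydroxyacetophenone | CC(=O)c1c(O)cc(O)cc1O | starting material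
2 | 1-[2,4-bis(benzyloxy)-6-hydroxyphenyl]ethanone | CC(=O)c1c(O)cc(OCc2ccccc2)cc1OCc1ccccc1 | intermediate
3 | 3-bromo-4-hydroxybenzaldehyde | O=Cc1ccc(O)c(Br)c1 | starting material
4 | 4-(benzyloxy)-3-bromobenzaldehyde | O=Cc1ccc(OCc2ccccc2)c(Br)c1 | intermediate
5 | (E)-1-[2,4-bis(benzyloxy)-6-hydroxyphenyl]-3-[4-(benzyloxy)-3-bromophenyl]prop-2-en-1-one | O=C(/C=C/c1ccc(OCc2ccccc2)c(Br)c1)c1c(O)cc(OCc2ccccc2)cc1OCc1ccccc1 | intermediate
6 | 5,7-bis(benzyloxy)-2-[4-(benzyloxy)-3-bromophenyl]-4H-chromen-4-one | O=c1cc(-c2ccc(OCc3ccccc3)c(Br)c2)oc2cc(OCc3ccccc3)cc(OCc3ccccc3)c12 | intermediate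
7 | 5,7-bis(benzyloxy)-2-[4-(benzyloxy)-3-(4,4,5,5-tetramethyl-1,3,2-dioxaborolan-2-yl)phenyl]-4H-chromen-4-one | O=c1cc(-c2ccc(OCc3ccccc3)c(B3OC(C)(C)C(C)(C)O3)c2)oc2cc(OCc3ccccc3)cc(OCc3ccccc3)c12 | intermediate
8 | 3-{2-(benzyloxy)-5-[5,7-bis(benzyloxy)-4-oxo-4H-chromen-2-yl]phenyl}-4-hydroxybenzaldehyde | O=Cc1ccc(O)c(-c2cc(-c3cc(=O)c4c(OCc5ccccc5)cc(OCc5ccccc5)cc4o3)ccc2OCc2ccccc2)c1 | intermediate
9 | benzyl 2-{2-(benzyloxy)-5-[5,7-bis(benzyloxy)-4-oxo-4H-chromen-2-yl]phenyl}-4-formylphenyl carbonate | O=Cc1ccc(OC(=O)OCc2ccccc2)c(-c2cc(-c3cc(=O)c4c(OCc5ccccc5)cc(OCc5ccccc5)cc4o3)ccc2OCc2ccccc2)c1 | intermediate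
10 | benzyl 2-{2-(benzyloxy)-5-[5,7-bis(benzyloxy)-4-oxo-4H-chromen-2-yl]phenyl}-4-[(2S)-4-oxooxetan-2-yl]phenyl carbonate | O=C1C[C@@H](c2ccc(OC(=O)OCc3ccccc3)c(-c3cc(-c4cc(=O)c5c(OCc6ccccc6)cc(OCc6ccccc6)cc5o4)ccc3OCc3ccccc3)c2)O1 | intermediate
11 | 3,5-bis(benzyloxy)phenol | Oc1cc(OCc2ccccc2)cc(OCc2ccccc2)c1 | starting material
12 | 3,5-bis(benzyloxy)-2-bromophenol | Oc1cc(OCc2ccccc2)cc(OCc2ccccc2)c1Br | intermediate
13 | [3,5-bis(benzyloxy)-2-bromophenoxy]trimethylsilane | C[Si](C)(C)Oc1cc(OCc2ccccc2)cc(OCc2ccccc2)c1Br | intermediate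
14 | lithium 3,5-bis(benzyloxy)-2-(trimethylsilyl)phenoxide | [Li+].[O-]c1cc(OCc2ccccc2)cc(OCc2ccccc2)c1[Si](C)(C)C | intermediate
15 | 3,5-bis(benzyloxy)-2-(trimethylsilyl)phenyl trifluoromethanesulfonate | C[Si](C)(C)c1c(OS(=O)(=O)C(F)(F)F)cc(OCc2ccccc2)cc1OCc1ccccc1 | intermediate
16 | 3,5-bis(benzyloxy)benzyne (1,2-didehydro-3,5-bis(benzyloxy)benzene) | C1#CC(OCc2ccccc2)=CC(OCc2ccccc2)=C1 | intermediate
17 | zwitterion of 10 O-arylated at the lactone ring oxygen, aryl anion at the carbon between that oxygen-bearing carbon and a benzyloxy-bearing carbon, (S) at C2 | O=C1C[C@@H](c2ccc(OC(=O)OCc3ccccc3)c(-c3cc(-c4cc(=O)c5c(OCc6ccccc6)cc(OCc6ccccc6)cc5o4)ccc3OCc3ccccc3)c2)[O+]1c1cc(OCc2ccccc2)cc(OCc2ccccc2)[c-]1 | intermediate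
18 | benzyl 2-{2-(benzyloxy)-5-[5,7-bis(benzyloxy)-4-oxo-4H-chromen-2-yl]phenyl}-4-[(2S)-5,7-bis(benzyloxy)-4-oxochroman-2-yl]phenyl carbonate | O=C1C[C@@H](c2ccc(OC(=O)OCc3ccccc3)c(-c3cc(-c4cc(=O)c5c(OCc6ccccc6)cc(OCc6ccccc6)cc5o4)ccc3OCc3ccccc3)c2)Oc2cc(OCc3ccccc3)cc(OCc3ccccc3)c21 | intermediate
19 | (2S)-2,3-dihydro-3',3'''-biapigenin, 2-{3-[5-((2S)-5,7-dihydroxy-4-oxochroman-2-yl)-2-hydroxyphenyl]-4-hydroxyphenyl}-5,7-dihydroxy-4H-chromen-4-one | O=C1C[C@@H](c2ccc(O)c(-c3cc(-c4cc(=O)c5c(O)cc(O)cc5o4)ccc3O)c2)Oc2cc(O)cc(O)c21 | target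

Total step count: 12.
Longest linear sequence: 9 steps (1, 3, 4, 5, 6, 7, 8, 11, 12).

Steps most likely to fail

1. Step 11 (the labelled step).
- **What may go wrong:** The lactone oxygen is a weak nucleophile, so the aryne may be used up by self-reaction or by the medium before it is captured. Attack through the carbonyl oxygen, fluoride-induced opening at the benzylic carbon, or fluoride attack on the carbonate would divert material. Any of these could also erode the configuration at C2 through ionisation.
- **Fallback:** It uses known chemistry, sets out from 9 (with 11 as partner) and comes back at 18. The two bonds to ring A are made one after the other in reversed order. Aldehyde 9 is taken through the conditions of step 8 with the pseudo-enantiomeric O-trimethylsilylquinine to give the (R)-β-lactone F1. The sodium salt of phenol 11 (NaH, THF/DMF, 0 °C) opens it at the benzylic carbon by SN2 alkyl–oxygen cleavage with inversion, the classical phenoxide/β-lactone reaction, to give the (S)-3-aryloxypropanoic acid F2. Intramolecular Friedel–Crafts acylation through the mixed anhydride (trifluoroacetic anhydride, CH2Cl2, 0 °C) then closes ring C and gives 18. It can occur at either of the two equivalent positions ortho to O1 on the phloroglucinol-type ring.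

2. Step 8.
- **What may go wrong:** The aromatic aldehyde may add the ammonium enolate too slowly, so that ketene dimerisation wins. Facial selectivity may be insufficient on this large, lithium-binding substrate. The product may lose CO2 on isolation.
- **Fallback:** It sets out from 9 and comes back at 10, with C–C bond formation and lactonisation separated. A catalytic asymmetric Mukaiyama aldol addition of 1-(tert-butylsulfanyl)-1-(trimethylsilyloxy)ethene is run with Ti(OiPr)4 and the BINOL antipode that delivers the S carbinol (Et2O, −20 °C, acidic work-up). This gives the (S)-β-hydroxy thioester F3. Thiophilic activation with Hg(OCOCF3)2 in MeCN at 25 °C closes the lactone by acyl substitution. The C–O bond at the stereocentre stays intact, so retention is expected.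

3. Step 12.
- **What may go wrong:** The flavone C2=C3 double bond may be saturated, the benzylic C2–O1 bond of the flavanone may be hydrogenolysed, or debenzylation may stall as the polyphenol precipitates on the catalyst.
- **Fallback:** It sets out from 18 and comes back at 19. Reductive cleavage is replaced by Lewis-acid dealkylation with a cation scavenger (BCl3, pentamethylbenzene, CH2Cl2, −78 °C, then MeOH). This removes benzyl ethers and the benzyl carbonate without hydrogen or a metal surface, and at a temperature at which ring C should not open. This fallback makes no new compound (F0).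

Further compounds
F1 | step 11 | benzyl 2-{2-(benzyloxy)-5-[5,7-bis(benzyloxy)-4-oxo-4H-chromen-2-yl]phenyl}-4-[(2R)-4-oxooxetan-2-yl]phenyl carbonate | O=C1C[C@H](c2ccc(OC(=O)OCc3ccccc3)c(-c3cc(-c4cc(=O)c5c(OCc6ccccc6)cc(OCc6ccccc6)cc5o4)ccc3OCc3ccccc3)c2)O1
F2 | step 11 | (3S)-3-[3,5-bis(benzyloxy)phenoxy]-3-{4-[(benzyloxycarbonyl)oxy]-3-{2-(benzyloxy)-5-[5,7-bis(benzyloxy)-4-oxo-4H-chromen-2-yl]phenyl}phenyl}propanoic acid | O=C(O)C[C@@H](c1ccc(OC(=O)OCc2ccccc2)c(-c2cc(-c3cc(=O)c4c(OCc5ccccc5)cc(OCc5ccccc5)cc4o3)ccc2OCc2ccccc2)c1)Oc1cc(OCc2ccccc2)cc(OCc2ccccc2)c1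
F3 | step 8 | S-tert-butyl (3S)-3-hydroxy-3-{4-[(benzyloxycarbonyl)oxy]-3-{2-(benzyloxy)-5-[5,7-bis(benzyloxy)-4-oxo-4H-chromen-2-yl]phenyl}phenyl}propanethioate | CC(C)(C)SC(=O)C[C@@H](c1ccc(OC(=O)OCc2ccccc2)c(-c2cc(-c3cc(=O)c4c(OCc5ccccc5)cc(OCc5ccccc5)cc4o3)ccc2OCc2ccccc2)c1)O
F0 | step 12 | none | none
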